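- Time comes first, since you want a quick number: here is what stands in the flask and what you asked.

starting material 20 mM; coupling partner 30.0 mM; free catalyst 100 µM; second catalyst 0.12 mM

    starting material + free catalyst → free catalyst + open intermediate (k1 = 2400 M⁻¹ s⁻¹)
    second catalyst + open intermediate ⇌ catalyst intermediate (K2 = 350 M⁻¹, k2 = 2100 M⁻¹ s⁻¹)
    coupling partner + catalyst intermediate → second catalyst + target (k3 = 81 M⁻¹ s⁻¹)
    2 free catalyst ⇌ resting dimer, settled at all times (K4 = 44000 M⁻¹)

- where a step has two of a species, its rate is k times that concentration squared, and two are used at each turn
- "the catalyst" is free catalyst with its forms; second catalyst is a second catalyst
- a form made of two catalysts counts as two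
- charge of starting material (flask): 20 mM

* the form that holds most of the catalyst when 5.0% of the starting material are converted (resting dimer / free catalyst)
* its share of the catalyst then
* factor on the rate of making target when 5.0% of the starting material are converted if coupling partner is charged twice over
* factor on the rate when 5.0% of the starting material are converted if free catalyst is charged at 500 µM instead

- The number I carry is 28.5 µM, the standing free catalyst, meaning what stays free once the balance with the resting dimer has taken its part of the charge, each dimer counting as two catalysts.
- That puts 71.5% of the catalyst in the resting dimer, the resting state, which is more than the 28.5% left free.
- Step one gives its free catalyst back each time, so starting material falls pseudo-first-order at 4.10 min⁻¹, and I expect 5.0% conversion after 0.750 s.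
- With 500 µM charged, the same balance gives 69.9 µM standing free catalyst and 86.0% in the resting dimer, so 5.00 times the charge buys 2.45 times the free catalyst, and that conversion comes after 0.306 s.
- My reckoning stops there, and I commit to no number for either factor on the rate.
- The forecast you sent names the resting dimer with 71.5%, the same share as mine, and gives a factor of 1.6 for doubled coupling partner and 0.86 for 500 µM of free catalyst. On the first factor it argues that “doubling coupling partner gives less than double because it also drains the catalyst intermediate”.
- The simulation gives the resting dimer with 71.5%, free catalyst with 28.5%, a factor of 1.65 for doubled coupling partner and 0.820 for 500 µM of free catalyst.
- In the flask as charged, the standing free catalyst of 28.5 µM puts the half-life of starting material at 0.169 min, and at 0.169 min open intermediate is made 3.59 times faster than it is used up, while catalyst intermediate falls back 2.6 times faster than it goes on. At 0.250 min that flask holds 51.8% as open intermediate, more than the 11.9% as target, and at 2.50 min catalyst intermediate is made 0.987 times as fast as it is used up. In the run with free catalyst charged at 500 µM instead of 100 µM, the standing free catalyst of 69.9 µM leaves 86.0% in the resting dimer, and at the same conversion that run reads 86.0%.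

The constants were drawn at random within sensible limits.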